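## The problem

The target 29 is a (2S,3S)-trans-2,3-diaryl-2,3-dihydrobenzofuran. Its benzo ring (ring A) carries a hydroxyl at C4 and a 2-(4-hydroxyphenyl)ethyl chain at C6; C2 carries a 2,4-dihydroxyphenyl group (ring B) and C3 a 3,5-dihydroxyphenyl group (ring C). A synthesis must gather three oxygenated arenes around the adjacent sp3 carbons C2 and C3, and must place the C3 substituent on the one ring A carbon that lies between two oxygens, the position least open to electrophilic substitution. Only one of the two stereocentres needs an outside source of chirality: while C3 is alpha to a carbonyl group it equilibrates to the trans arrangement under control of C2, and once C3 is fixed any reversible opening of O1–C2 recloses trans under control of C3. The O1–C2 bond is the fragile part, a benzylic ether activated by the ortho and para oxygens of ring B; it can ionise under strong acid and, once the para hydroxyl is free, open through a quinone methide under base. The six free phenols are air-sensitive and should appear only at the end, and C3, a methine flanked by ring A and the C2 aryl group, is a poor place for a late aryl–carbon coupling. Ring C itself makes such a coupling unnecessary: its two hydroxyls are meta to each other and its attachment carbon C1' is meta to both, the pattern left when a 3,5,7-triketo acid folds so that C2 adds to the C7 carbonyl. If C7 of that chain is an acyl carbon on C3, ring C can be grown from a C3 carboxyl group by forming the C1'–C2' bond, and the carboxyl left on C2' is removed afterwards.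

## Retrosynthesis

**29 from 28.** The four aryl O–CH3 bonds are cut last. Methyl is chosen for every travelling phenol because the ring A oxygen beside the carbene carbon of 13 must offer no C–H bond in a five-membered insertion geometry; a benzyl, isopropyl or MOM group there would compete, a methyl could only give a four-membered ring. Ring C needs no protection, since it is formed as a free resorcinol. The forward step must cleave four ethers without ionising O1–C2.

**28 from 26.** The bond between C2' of ring C and its carboxyl carbon is cut; this carboxyl is the C1 residue of the polyketide chain. An allyl ester (26) is preferred to a methyl ester because the carbonyl sits between a hydroxyl and the branched C3 substituent and would resist saponification, whereas the allyl group can be removed at its own carbon. The free acid 27 then has to lose CO2 on heating.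

**26 from 22.** This is the strategic cut: C1'–C2' of ring C (C7–C2 of the chain), together with the ester C–O bond. The neighbouring cut, C3–C1', would require an aryl coupling at a hindered, enolisable benzylic carbon and offers no way to use the meta-dioxygen pattern. Precursor 22 has one ring fewer and carries ring C as a linear masked triketo acid; the passage runs through 23, 24 and 25. The forward reaction must close through carbon and not oxygen, and must leave C3 trans.

**22 from 16 and 19.** The bond between the acyl carbon on C3 and the adjacent methylene is cut. This divides the chain into the C3 carboxylic acid 16, activated as 20, and the four-carbon keto-dioxinone 19, used as its dianion 21; 19 comes in one step from commercial 17 through 18. Cutting one bond further along the chain would need a methyl ketone on C3 and a less available dioxinone acyl donor. The forward Claisen condensation has to tolerate the acidic C3–H of 20.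

**16 from 14 and 13.** The C2–C3 bond is cut as a carbene C–H insertion. Of the three ring bonds that could be formed last, this one creates C2 under catalyst control and leaves an ester on C3, exactly the acyl handle the chain extension needs. The cis ester 14 is epimerised through trans ester 15 and hydrolysed to 16. Precursor 13 is acyclic and achiral.

**13 from 12, and 12 from 10 and 11.** The diazo group is removed (diazo transfer forward) and the aryl O–CH2 bond is cut to phenol 10 and alcohol 11, which supplies ring B complete. A Mitsunobu etherification avoids the unstable benzylic halide of 11.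

**10 from 9, 8 and 6.** The bond between ring A and its acetic acid arm is cut at the carbon between the two oxygens. Only directed metalation reaches this position selectively, so 6 is lithiated to 7 and given a two-carbon arm with ethylene oxide (8); oxidation gives 9, and acidic methanol forms the ester and removes the MOM director in one operation (10).

**6 from 5, 2 and 3, and 2 from 1.** The bibenzyl CH2–CH2 bond is traced to a stilbene double bond (5) made by Wittig reaction of aldehyde 2 with ylide 4 from salt 3. Aldehyde 2 is the MOM ether of commercial 1, so the protecting group needed for metalation is installed before the phenol can interfere with the ylide.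

## Roads not taken

**Alternative 1:** The cut is O1–C2, with ring A carried as a cyclohexane-1,3-dione. A spirocyclopropane dione A2 is treated with Sc(OTf)3; the cyclopropane bond to the carbon bearing the 2,4-dimethoxyphenyl group ionises and the dione enolate oxygen closes O1–C2 to give tetrahydrobenzofuranone A1 (Cloke–Wilson ring expansion).
- Merits: both aryl groups are in place before the heterocycle forms; the opening is directed by the better cation-stabilising aryl; the route to A1 is clearly shorter than the route to 22; the C4 oxygen emerges unprotected.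
- Weak points: C3 is untouched in the ring expansion, so its absolute configuration would have to come from an asymmetric cyclopropanation of an internal diaryl alkene by an acceptor/acceptor carbene, which cannot be relied on. Ring A of A1 must then be dehydrogenated without also dehydrogenating C2–C3, which would give a fully aromatic benzofuran and erase both stereocentres.
- Comparison: in step count this road is better. The chosen plan sets against it a catalyst-controlled C2 from an established enantioselective reaction class (step 9) and no oxidation on the heterocycle.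

**Alternative 2:** The cut removes both aryl–carbon bonds at C2 and C3 in one step. Ring A alkenyl boronate A4, aryllithium A5 and aryl triflate A6 combine under Pd(OAc)2 and a MandyPhos ligand: the aryl of A5 migrates from boron to the carbon that becomes C2 while palladium delivers the aryl of A6 to the carbon that becomes C3, giving boronic ester A3. No ring closes; oxidation of the C–B bond and an invertive closure of O1–C2 would follow.
- Merits: it is the most convergent plan; both stereocentres come from one catalyst; ring C arrives as a finished arene with no surplus carbon to remove.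
- Weak points: palladium must deliver an aryl to a carbon of A4 that carries a 2,6-dioxygenated aryl, and the migrating aryl of A5 is ortho-substituted; both lie outside the unhindered substrates for which conjunctive coupling is established. The later displacement at a 2,4-dimethoxybenzylic carbon would probably ionise rather than invert, although the trans ring is the thermodynamic outcome anyway.
- Comparison: if its key step worked it would be superior in convergence and length. The chosen plan keeps every bond-forming event within known substrate scope, at the price of a longer linear sequence and one carbon lost as CO2.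

**Alternative 3:** The cut is C3–C3a. Irradiation of 3-diazoflavanone A8 in methanol with NaOMe triggers a Wolff rearrangement: the ring A carbon migrates to the carbene carbon, the pyranone contracts, and the ketene is trapped as trans ester A7, which is the same compound as 15. This road therefore replaces only steps 4–10 and still needs the ring C construction.
- Merits: A8 comes from chalcone-type chemistry through its parent flavanone A9; no metal carbene is involved, and the hindered diazo transfer of step 8 is avoided.
- Weak points: the acyl group of A9 must again be placed on the carbon between two oxygens, so nothing is saved there. C2 of A9 and A8 can open by retro-oxa-Michael reaction under the basic conditions of diazo transfer and photolysis, and the Wolff step sets no absolute configuration.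
- Comparison: the length to A7 is about equal and it avoids two of the riskier steps of the chosen route. The chosen plan sets against it that C2 is created in the enantio-determining step and never sits beside an enolisable ketone in a ring that can open.

Key step: step 13

Assumption: Rh2(PTTL)4, the dirhodium tetrakis[N-phthaloyl-tert-leucinate] catalyst, is defined as the enantiomer that selects the benzylic hydrogen whose replacement gives 2S.

## Route

Step 1
Reactants: 1 3-hydroxy-5-methoxybenzaldehyde
Product: 2 3-methoxy-5-(methoxymethoxy)benzaldehyde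
Conditions: MOMCl, i-Pr2NEt, CH2Cl2, 0 °C to rt
Reagents that add atoms: chloromethyl methyl ether (MOMCl), COCCl
Why: O-alkylation of the phenol under amine base; the MOM ether is stable to ylide and hydrogenation and later cooperates with the methoxy group in directing lithiation.

Step 2
Reactants: 2 3-methoxy-5-(methoxymethoxy)benzaldehyde; 3 (4-methoxybenzyl)triphenylphosphonium chloride
Product: 5 1-methoxy-3-(methoxymethoxy)-5-[2-(4-methoxyphenyl)ethenyl]benzene (E/Z mixture), via (4-methoxybenzylidene)triphenylphosphorane 4 (not isolated)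
Conditions: 3, KOtBu, THF, 0 °C; then 2, 0 °C to rt
Reagents that add atoms: none
Why: Wittig olefination of an aryl aldehyde with a semi-stabilised benzylic ylide; the alkene geometry is irrelevant because the double bond is hydrogenated next.

Step 3
Reactants: 5 1-methoxy-3-(methoxymethoxy)-5-[2-(4-methoxyphenyl)ethenyl]benzene
Product: 6 1-methoxy-3-(methoxymethoxy)-5-[2-(4-methoxyphenyl)ethyl]benzene
Conditions: H2 (1 atm), 10% Pd/C, EtOAc, rt
Reagents that add atoms: none
Why: Heterogeneous catalytic hydrogenation of a stilbene; no hydrogenolysable group is present and the MOM acetal is inert under neutral conditions.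

Step 4
Reactants: 6 1-methoxy-3-(methoxymethoxy)-5-[2-(4-methoxyphenyl)ethyl]benzene
Product: 8 2-{2-methoxy-6-(methoxymethoxy)-4-[2-(4-methoxyphenyl)ethyl]phenyl}ethanol, via aryllithium 7 (not isolated)
Conditions: n-BuLi, TMEDA, THF, 0 °C; then ethylene oxide, 0 °C to rt
Reagents that add atoms: ethylene oxide (oxirane), C1CO1
Why: Directed ortho-metalation; the OMOM and OMe groups cooperate so that lithiation occurs at the carbon between them, and the aryllithium opens the epoxide by SN2 attack to install the two-carbon arm.

Step 5
Reactants: 8 2-{2-methoxy-6-(methoxymethoxy)-4-[2-(4-methoxyphenyl)ethyl]phenyl}ethanol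
Product: 9 {2-methoxy-6-(methoxymethoxy)-4-[2-(4-methoxyphenyl)ethyl]phenyl}acetic acid
Conditions: TEMPO (cat.), PhI(OAc)2, MeCN–H2O, rt
Reagents that add atoms: water, O
Why: Nitroxyl-catalysed oxidation of a primary alcohol through the aldehyde hydrate to the acid; the near-neutral medium spares the MOM acetal and the electron-rich rings.

Step 6
Reactants: 9 {2-methoxy-6-(methoxymethoxy)-4-[2-(4-methoxyphenyl)ethyl]phenyl}acetic acid
Product: 10 methyl {2-hydroxy-6-methoxy-4-[2-(4-methoxyphenyl)ethyl]phenyl}acetate
Conditions: HCl (1.25 M in MeOH), 40 °C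
Reagents that add atoms: methanol, CO
Why: Fischer esterification and acetal methanolysis run together in acidic methanol; the excess methanol keeps the hydroxy ester from lactonising, and the solution is neutralised before concentration.

Step 7
Reactants: 10 methyl {2-hydroxy-6-methoxy-4-[2-(4-methoxyphenyl)ethyl]phenyl}acetate; 11 2,4-dimethoxybenzyl alcohol
Product: 12 methyl {2-[(2,4-dimethoxybenzyl)oxy]-6-methoxy-4-[2-(4-methoxyphenyl)ethyl]phenyl}acetate
Conditions: PPh3, DIAD, THF, 0 °C to rt
Reagents that add atoms: none
Why: Mitsunobu etherification of a phenol with a primary benzylic alcohol; it avoids the unstable 2,4-dimethoxybenzyl halide and exposes the ester to no strong base.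

Step 8
Reactants: 12 methyl {2-[(2,4-dimethoxybenzyl)oxy]-6-methoxy-4-[2-(4-methoxyphenyl)ethyl]phenyl}acetate
Product: 13 methyl diazo{2-[(2,4-dimethoxybenzyl)oxy]-6-methoxy-4-[2-(4-methoxyphenyl)ethyl]phenyl}acetate
Conditions: p-ABSA, DBU, MeCN, 0 °C to rt
Reagents that add atoms: 4-acetamidobenzenesulfonyl azide (p-ABSA), CC(=O)Nc1ccc(cc1)S(=O)(=O)N=[N+]=[N-]
Why: Regitz diazo transfer from a sulfonyl azide to the aryl-activated ester methylene, the standard entry to aryldiazoacetates.

Step 9
Reactants: 13 methyl diazo{2-[(2,4-dimethoxybenzyl)oxy]-6-methoxy-4-[2-(4-methoxyphenyl)ethyl]phenyl}acetate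
Product: 14 methyl (2S,3R)-2-(2,4-dimethoxyphenyl)-4-methoxy-6-[2-(4-methoxyphenyl)ethyl]-2,3-dihydro-1-benzofuran-3-carboxylate (cis)
Conditions: Rh2(PTTL)4 (1 mol %, enantiomer as required for 14), toluene, −60 °C
Reagents that add atoms: none
Why: Intramolecular 1,5 C–H insertion of a donor/acceptor rhodium carbene into the ether benzylic C–H, which the electron-rich aryl activates; the chiral carboxylate ligands choose between the two enantiotopic hydrogens and so set C2 (S), while the cis ester is the kinetic product and C3 (R) is provisional.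

Step 10
Reactants: 14 methyl (2S,3R)-2-(2,4-dimethoxyphenyl)-4-methoxy-6-[2-(4-methoxyphenyl)ethyl]-2,3-dihydro-1-benzofuran-3-carboxylate
Product: 16 (2S,3S)-2-(2,4-dimethoxyphenyl)-4-methoxy-6-[2-(4-methoxyphenyl)ethyl]-2,3-dihydro-1-benzofuran-3-carboxylic acid (trans), via trans methyl ester 15 (not isolated)
Conditions: NaOMe, MeOH, rt; then aq. NaOH, 60 °C; then cold 1 M HCl to pH 4
Reagents that add atoms: sodium hydroxide, [Na+].[OH-]
Why: Methoxide epimerises the ester alpha-carbon to the more stable trans isomer under control of C2 (C3 becomes S), and saponification follows; ring opening by beta-elimination of the phenoxide is the reverse of a 5-endo-trig closure and is stereoelectronically slow.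

Step 11
Reactants: 17 2,2,6-trimethyl-4H-1,3-dioxin-4-one
Product: 19 2,2-dimethyl-6-(2-oxopropyl)-4H-1,3-dioxin-4-one, via lithium dienolate 18 (not isolated)
Conditions: LiHMDS, THF, −78 °C; then AcCl (0.5 equiv), −78 °C
Reagents that add atoms: acetyl chloride, CC(Cl)=O
Why: Deprotonation at the 6-methyl group gives the extended dienolate, which is C-acylated at its exocyclic carbon (vinylogous Claisen condensation); half of the dienolate serves as base for the more acidic product.

Step 12
Reactants: 16 (2S,3S)-2-(2,4-dimethoxyphenyl)-4-methoxy-6-[2-(4-methoxyphenyl)ethyl]-2,3-dihydro-1-benzofuran-3-carboxylic acid; 19 2,2-dimethyl-6-(2-oxopropyl)-4H-1,3-dioxin-4-one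
Product: 22 6-{4-[(2S,3S)-2-(2,4-dimethoxyphenyl)-4-methoxy-6-[2-(4-methoxyphenyl)ethyl]-2,3-dihydro-1-benzofuran-3-yl]-2,4-dioxobutyl}-2,2-dimethyl-4H-1,3-dioxin-4-one, via acyl imidazole 20 (not isolated), via dilithium dianion 21 (not isolated)
Conditions: 16, CDI, THF, rt; 19, LDA (2 equiv), THF, −78 °C; then 20 added to 21 (2.5 equiv), −78 to −40 °C; AcOH
Reagents that add atoms: none
Why: Claisen condensation of a 1,3-dicarbonyl dianion at its terminal carbon with an acyl imidazole, a known way to diketo-dioxinones; if the dianion instead removes the C3 proton, the acyl imidazole can collapse to an arylketene that the excess dianion acylates at the same carbon, and protonation returns the more stable trans arrangement.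

Step 13
Reactants: 22 6-{4-[(2S,3S)-2-(2,4-dimethoxyphenyl)-4-methoxy-6-[2-(4-methoxyphenyl)ethyl]-2,3-dihydro-1-benzofuran-3-yl]-2,4-dioxobutyl}-2,2-dimethyl-4H-1,3-dioxin-4-one
Product: 26 allyl 2,4-dihydroxy-6-[(2S,3S)-2-(2,4-dimethoxyphenyl)-4-methoxy-6-[2-(4-methoxyphenyl)ethyl]-2,3-dihydro-1-benzofuran-3-yl]benzoate, via acylketene 23 (not isolated), via allyl triketo ester 24 (not isolated), via cyclic aldol 25 (not isolated)
Conditions: allyl alcohol, toluene, 110 °C; then Cs2CO3, allyl alcohol–THF, rt; then AcOH
Reagents that add atoms: allyl alcohol (prop-2-en-1-ol), C=CCO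
Why: Above about 100 °C the dioxinone ring of 22 fragments in a retro-[4+2] reaction to acetone and acylketene 23, to which allyl alcohol adds to give the open 3,5,7-triketo ester 24. Cs2CO3 then forms the enolate at the C2 methylene between the ester and the C3 ketone, and this carbon adds to the C7 ketone, the acyl carbon on the heterocycle; the ring closes as a six-membered 6-(enolendo)-exo-trig aldol to 25, which loses water and enolises to the arene, so that C1'–C2' of ring C is the bond made. The closest known reaction type is the aromatisation of diketo-dioxinones, through their triketo esters, to 6-substituted 2,4-dihydroxybenzoates by ketene trapping and carbonate-mediated aldol condensation. No stereocentre from the closure survives, since the carbinol carbon of 25 becomes aromatic C1'. The selectivity needed is carbon aldol from C2 to C7 rather than Claisen closure from C6 to C1 or lactonisation of an enol oxygen onto the ester; an ester terminus (a poor acyl donor), a mild carbonate base at room temperature and excess alcohol during the thermolysis favour the aldol. C3 of the heterocycle is alpha to C7, but the 1,3-diketone enolises across C6 and any equilibration at C3 leads to the wanted trans isomer; after aromatisation C3 can no longer enolise. Allyl alcohol replaces methanol only so that the hindered ester can later be removed at its allyl group, and its use as co-solvent in the base stage makes any transesterification degenerate.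

Step 14
Reactants: 26 allyl 2,4-dihydroxy-6-[(2S,3S)-2-(2,4-dimethoxyphenyl)-4-methoxy-6-[2-(4-methoxyphenyl)ethyl]-2,3-dihydro-1-benzofuran-3-yl]benzoate
Product: 28 5-[(2S,3S)-2-(2,4-dimethoxyphenyl)-4-methoxy-6-[2-(4-methoxyphenyl)ethyl]-2,3-dihydro-1-benzofuran-3-yl]benzene-1,3-diol, via resorcylic acid 27 (not isolated)
Conditions: Pd(PPh3)4 (5 mol %), morpholine, THF, rt; then pH 4 work-up; DMF, 110 °C
Reagents that add atoms: none
Why: Tsuji–Trost deallylation: zerovalent palladium ionises the allyl ester to a pi-allyl complex that morpholine captures, so the acid is freed without attack at the hindered carbonyl; the 2,4-dihydroxybenzoic acid then loses CO2 on heating by ipso-protonation, as beta-resorcylic acids do.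

Step 15
Reactants: 28 5-[(2S,3S)-2-(2,4-dimethoxyphenyl)-4-methoxy-6-[2-(4-methoxyphenyl)ethyl]-2,3-dihydro-1-benzofuran-3-yl]benzene-1,3-diol
Product: 29 4-[(2S,3S)-3-(3,5-dihydroxyphenyl)-4-hydroxy-6-[2-(4-hydroxyphenyl)ethyl]-2,3-dihydro-1-benzofuran-2-yl]benzene-1,3-diol
Conditions: BBr3, CH2Cl2, −78 to 0 °C; then H2O
Reagents that add atoms: none
Why: Lewis acid cleavage of aryl methyl ethers, bromide attacking the methyl carbon of the boron-bound ether; the reaction is kept cold to spare the O1–C2 benzylic ether, and should that bond open, reclosure from the ring A phenol is governed by the fixed C3 and returns the trans ring.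

## Compound list

1 | 3-hydroxy-5-methoxybenzaldehyde | COc1cc(O)cc(C=O)c1 | starting material
2 | 3-methoxy-5-(methoxymethoxy)benzaldehyde | COCOc1cc(OC)cc(C=O)c1 | intermediate
3 | (4-methoxybenzyl)triphenylphosphonium chloride | COc1ccc(C[P+](c2ccccc2)(c2ccccc2)c2ccccc2)cc1.[Cl-] | starting material
4 | (4-methoxybenzylidene)triphenylphosphorane | COc1ccc(C=P(c2ccccc2)(c2ccccc2)c2ccccc2)cc1 | intermediate
5 | 1-methoxy-3-(methoxymethoxy)-5-[2-(4-methoxyphenyl)ethenyl]benzene (E/Z mixture) | COCOc1cc(OC)cc(C=Cc2ccc(OC)cc2)c1 | intermediate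
6 | 1-methoxy-3-(methoxymethoxy)-5-[2-(4-methoxyphenyl)ethyl]benzene | COCOc1cc(OC)cc(CCc2ccc(OC)cc2)c1 | intermediate
7 | {2-methoxy-6-(methoxymethoxy)-4-[2-(4-methoxyphenyl)ethyl]phenyl}lithium | COCOc1cc(CCc2ccc(OC)cc2)cc(OC)c1[Li] | intermediate
8 | 2-{2-methoxy-6-(methoxymethoxy)-4-[2-(4-methoxyphenyl)ethyl]phenyl}ethanol | COCOc1cc(CCc2ccc(OC)cc2)cc(OC)c1CCO | intermediate
9 | {2-methoxy-6-(methoxymethoxy)-4-[2-(4-methoxyphenyl)ethyl]phenyl}acetic acid | COCOc1cc(CCc2ccc(OC)cc2)cc(OC)c1CC(=O)O | intermediate
10 | methyl {2-hydroxy-6-methoxy-4-[2-(4-methoxyphenyl)ethyl]phenyl}acetate | COC(=O)Cc1c(O)cc(CCc2ccc(OC)cc2)cc1OC | intermediate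
11 | 2,4-dimethoxybenzyl alcohol | COc1ccc(CO)c(OC)c1 | starting material
12 | methyl {2-[(2,4-dimethoxybenzyl)oxy]-6-methoxy-4-[2-(4-methoxyphenyl)ethyl]phenyl}acetate | COC(=O)Cc1c(OCc2ccc(OC)cc2OC)cc(CCc2ccc(OC)cc2)cc1OC | intermediate
13 | methyl diazo{2-[(2,4-dimethoxybenzyl)oxy]-6-methoxy-4-[2-(4-methoxyphenyl)ethyl]phenyl}acetate | COC(=O)C(=[N+]=[N-])c1c(OCc2ccc(OC)cc2OC)cc(CCc2ccc(OC)cc2)cc1OC | intermediate
14 | methyl (2S,3R)-2-(2,4-dimethoxyphenyl)-4-methoxy-6-[2-(4-methoxyphenyl)ethyl]-2,3-dihydro-1-benzofuran-3-carboxylate (cis) | COc1ccc(CCc2cc(OC)c3c(c2)O[C@H](c2ccc(OC)cc2OC)[C@@H]3C(=O)OC)cc1 | intermediate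
15 | methyl (2S,3S)-2-(2,4-dimethoxyphenyl)-4-methoxy-6-[2-(4-methoxyphenyl)ethyl]-2,3-dihydro-1-benzofuran-3-carboxylate (trans) | COc1ccc(CCc2cc(OC)c3c(c2)O[C@H](c2ccc(OC)cc2OC)[C@H]3C(=O)OC)cc1 | intermediate
16 | (2S,3S)-2-(2,4-dimethoxyphenyl)-4-methoxy-6-[2-(4-methoxyphenyl)ethyl]-2,3-dihydro-1-benzofuran-3-carboxylic acid (trans) | COc1ccc(CCc2cc(OC)c3c(c2)O[C@H](c2ccc(OC)cc2OC)[C@H]3C(=O)O)cc1 | intermediate
17 | 2,2,6-trimethyl-4H-1,3-dioxin-4-one | CC1=CC(=O)OC(C)(C)O1 | starting material
18 | lithium 2,2-dimethyl-6-methylidene-6H-1,3-dioxin-4-olate (dienolate of 17) | C=C1C=C(O[Li])OC(C)(C)O1 | intermediate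
19 | 2,2-dimethyl-6-(2-oxopropyl)-4H-1,3-dioxin-4-one | CC(=O)CC1=CC(=O)OC(C)(C)O1 | intermediate
20 | 1-{[(2S,3S)-2-(2,4-dimethoxyphenyl)-4-methoxy-6-[2-(4-methoxyphenyl)ethyl]-2,3-dihydro-1-benzofuran-3-yl]carbonyl}-1H-imidazole | COc1ccc(CCc2cc(OC)c3c(c2)O[C@H](c2ccc(OC)cc2OC)[C@H]3C(=O)n2ccnc2)cc1 | intermediate
21 | dilithium dianion of 19 (bis-enolate) | C=C(O[Li])C=C1C=C(O[Li])OC(C)(C)O1 | intermediate
22 | 6-{4-[(2S,3S)-2-(2,4-dimethoxyphenyl)-4-methoxy-6-[2-(4-methoxyphenyl)ethyl]-2,3-dihydro-1-benzofuran-3-yl]-2,4-dioxobutyl}-2,2-dimethyl-4H-1,3-dioxin-4-one | COc1ccc(CCc2cc(OC)c3c(c2)O[C@H](c2ccc(OC)cc2OC)[C@H]3C(=O)CC(=O)CC2=CC(=O)OC(C)(C)O2)cc1 | intermediate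
23 | 7-[(2S,3S)-2-(2,4-dimethoxyphenyl)-4-methoxy-6-[2-(4-methoxyphenyl)ethyl]-2,3-dihydro-1-benzofuran-3-yl]hept-1-ene-1,3,5,7-tetrone (acylketene) | COc1ccc(CCc2cc(OC)c3c(c2)O[C@H](c2ccc(OC)cc2OC)[C@H]3C(=O)CC(=O)CC(=O)C=C=O)cc1 | intermediate
24 | allyl 7-[(2S,3S)-2-(2,4-dimethoxyphenyl)-4-methoxy-6-[2-(4-methoxyphenyl)ethyl]-2,3-dihydro-1-benzofuran-3-yl]-3,5,7-trioxoheptanoate | COc1ccc(CCc2cc(OC)c3c(c2)O[C@H](c2ccc(OC)cc2OC)[C@H]3C(=O)CC(=O)CC(=O)CC(=O)OCC=C)cc1 | intermediate
25 | allyl 2-hydroxy-4,6-dioxo-2-[(2S,3S)-2-(2,4-dimethoxyphenyl)-4-methoxy-6-[2-(4-methoxyphenyl)ethyl]-2,3-dihydro-1-benzofuran-3-yl]cyclohexane-1-carboxylate (ring carbons C1 and C2 unassigned) | COc1ccc(CCc2cc(OC)c3c(c2)O[C@H](c2ccc(OC)cc2OC)[C@H]3C2(O)CC(=O)CC(=O)C2C(=O)OCC=C)cc1 | intermediate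
26 | allyl 2,4-dihydroxy-6-[(2S,3S)-2-(2,4-dimethoxyphenyl)-4-methoxy-6-[2-(4-methoxyphenyl)ethyl]-2,3-dihydro-1-benzofuran-3-yl]benzoate | COc1ccc(CCc2cc(OC)c3c(c2)O[C@H](c2ccc(OC)cc2OC)[C@H]3c2cc(O)cc(O)c2C(=O)OCC=C)cc1 | intermediate
27 | 2,4-dihydroxy-6-[(2S,3S)-2-(2,4-dimethoxyphenyl)-4-methoxy-6-[2-(4-methoxyphenyl)ethyl]-2,3-dihydro-1-benzofuran-3-yl]benzoic acid | COc1ccc(CCc2cc(OC)c3c(c2)O[C@H](c2ccc(OC)cc2OC)[C@H]3c2cc(O)cc(O)c2C(=O)O)cc1 | intermediate
28 | 5-[(2S,3S)-2-(2,4-dimethoxyphenyl)-4-methoxy-6-[2-(4-methoxyphenyl)ethyl]-2,3-dihydro-1-benzofuran-3-yl]benzene-1,3-diol | COc1ccc(CCc2cc(OC)c3c(c2)O[C@H](c2ccc(OC)cc2OC)[C@H]3c2cc(O)cc(O)c2)cc1 | intermediate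
29 | 4-[(2S,3S)-3-(3,5-dihydroxyphenyl)-4-hydroxy-6-[2-(4-hydroxyphenyl)ethyl]-2,3-dihydro-1-benzofuran-2-yl]benzene-1,3-diol | Oc1ccc(CCc2cc(O)c3c(c2)O[C@H](c2ccc(O)cc2O)[C@H]3c2cc(O)cc(O)c2)cc1 | target

## Step count and risk

Total: 15 steps. Longest linear sequence: 14 steps (steps 1–10 and 12–15); step 11 is a one-step side branch.

**Step 13 (key step).** The most likely failure is ring closure through oxygen instead of carbon: an enol oxygen of 24 lactonises onto the ester, or 23 is captured internally, giving a 4-hydroxy-2-pyranone. This is plausible because the carbon aldol must reach a ketone that carries the branched C3 substituent and is therefore slowed. The fallback closes the ring before the carboxyl is unmasked. It sets out from 22: Et3N in CH2Cl2 at room temperature, without heating, lets the dioxinone dienolate carbon add to the C7 ketone and gives, after dehydration, 7-hydroxy-2,2-dimethyl-5-[(2S,3S)-2-(2,4-dimethoxyphenyl)-4-methoxy-6-[2-(4-methoxyphenyl)ethyl]-2,3-dihydro-1-benzofuran-3-yl]-4H-1,3-benzodioxin-4-one F1, in which the carboxyl stays tied up as the acetonide and cannot lactonise. Aqueous KOH in ethanol then opens the acyl ketal of F1 to acid 27, where the fallback rejoins the route at the heating stage of step 14.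

**Step 12.** The risk is proton transfer from C3–H of 20 to the dianion that ends in an unreactive enolate (16 returned on work-up) or in beta-elimination of the ring A phenoxide, since this hydrogen is both benzylic and alpha to the activated acyl group. The fallback sets out from 15, isolated by stopping step 10 before hydroxide is added. Reduction with i-Bu2AlH in CH2Cl2 at −78 °C gives (2S,3S)-2-(2,4-dimethoxyphenyl)-4-methoxy-6-[2-(4-methoxyphenyl)ethyl]-2,3-dihydro-1-benzofuran-3-carbaldehyde F2, to which dianion 21 adds at −78 °C faster than it can enolise an aldehyde. The product is 6-{4-[2-(2,4-dimethoxyphenyl)-4-methoxy-6-[2-(4-methoxyphenyl)ethyl]-2,3-dihydro-1-benzofuran-3-yl]-4-hydroxy-2-oxobutyl}-2,2-dimethyl-4H-1,3-dioxin-4-one F3 (trans ring unchanged, both carbinol epimers), and Dess–Martin periodinane oxidises it to 22.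

**Step 9.** The risk is poor discrimination between the two benzylic hydrogens, or diversion of the carbene to other pathways: both ortho positions of the carbene-bearing ring are substituted and the ortho-methoxy group of the benzyl ether crowds the reacting C–H. The fallback gives up catalyst control and resolves. It sets out from 13: Rh2(OAc)4 in CH2Cl2 gives racemic methyl cis-2-(2,4-dimethoxyphenyl)-4-methoxy-6-[2-(4-methoxyphenyl)ethyl]-2,3-dihydro-1-benzofuran-3-carboxylate F4, and NaOMe in methanol converts it to racemic methyl trans-2-(2,4-dimethoxyphenyl)-4-methoxy-6-[2-(4-methoxyphenyl)ethyl]-2,3-dihydro-1-benzofuran-3-carboxylate F5. Preparative chromatography on a chiral stationary phase separates the enantiomers; the (2S,3S) half is 15, which re-enters at the hydroxide stage of step 10.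

**Step 8.** The risk is incomplete deprotonation of the benzylic methylene by DBU: the two ortho oxygens twist ring A out of conjugation with the enolate and lower the acidity, so diazo transfer may stall. The fallback activates the position by acylation. It sets out from 12: LiHMDS in THF at −78 °C followed by 2,2,2-trifluoroethyl trifluoroacetate gives methyl 2-{2-[(2,4-dimethoxybenzyl)oxy]-6-methoxy-4-[2-(4-methoxyphenyl)ethyl]phenyl}-4,4,4-trifluoro-3-oxobutanoate F6. Treatment with p-ABSA and Et3N in MeCN then transfers the diazo group with loss of the trifluoroacetyl group (detrifluoroacetylative diazo transfer) and gives 13.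

**Step 15.** The risk is ionisation of O1–C2 by the Lewis acid in competition with O–methyl cleavage, followed by Friedel–Crafts alkylation of a neighbouring electron-rich ring or loss of material in ring-opened form. The fallback uses a nucleophile instead of a Lewis acid. It sets out from 28 and ends at 29: NaSEt in DMF at 130 °C removes the methyl groups by SN2 attack of thiolate on carbon. Any quinone methide opening of O1–C2 under these basic conditions is reversible and C3 returns the trans ring on acidification. No new intermediate is formed.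

## Further compounds

F1 | step 13 | 7-hydroxy-2,2-dimethyl-5-[(2S,3S)-2-(2,4-dimethoxyphenyl)-4-methoxy-6-[2-(4-methoxyphenyl)ethyl]-2,3-dihydro-1-benzofuran-3-yl]-4H-1,3-benzodioxin-4-one | COc1ccc(CCc2cc(OC)c3c(c2)O[C@H](c2ccc(OC)cc2OC)[C@H]3c2cc(O)cc4OC(C)(C)OC(=O)c24)cc1
F2 | step 12 | (2S,3S)-2-(2,4-dimethoxyphenyl)-4-methoxy-6-[2-(4-methoxyphenyl)ethyl]-2,3-dihydro-1-benzofuran-3-carbaldehyde | COc1ccc(CCc2cc(OC)c3c(c2)O[C@H](c2ccc(OC)cc2OC)[C@H]3C=O)cc1
F3 | step 12 | 6-{4-[2-(2,4-dimethoxyphenyl)-4-methoxy-6-[2-(4-methoxyphenyl)ethyl]-2,3-dihydro-1-benzofuran-3-yl]-4-hydroxy-2-oxobutyl}-2,2-dimethyl-4H-1,3-dioxin-4-one (trans ring as in 15; descriptors 2S,3R by the priority rules; both carbinol epimers) | COc1ccc(CCc2cc(OC)c3c(c2)O[C@H](c2ccc(OC)cc2OC)[C@H]3C(O)CC(=O)CC2=CC(=O)OC(C)(C)O2)cc1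
F4 | step 9 | racemic methyl cis-2-(2,4-dimethoxyphenyl)-4-methoxy-6-[2-(4-methoxyphenyl)ethyl]-2,3-dihydro-1-benzofuran-3-carboxylate (both enantiomers) | COc1ccc(CCc2cc(OC)c3c(c2)O[C@H](c2ccc(OC)cc2OC)[C@@H]3C(=O)OC)cc1.COc1ccc(CCc2cc(OC)c3c(c2)O[C@@H](c2ccc(OC)cc2OC)[C@H]3C(=O)OC)cc1
F5 | step 9 | racemic methyl trans-2-(2,4-dimethoxyphenyl)-4-methoxy-6-[2-(4-methoxyphenyl)ethyl]-2,3-dihydro-1-benzofuran-3-carboxylate (15 and its 2R,3R enantiomer) | COc1ccc(CCc2cc(OC)c3c(c2)O[C@H](c2ccc(OC)cc2OC)[C@H]3C(=O)OC)cc1.COc1ccc(CCc2cc(OC)c3c(c2)O[C@@H](c2ccc(OC)cc2OC)[C@@H]3C(=O)OC)cc1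
F6 | step 8 | methyl 2-{2-[(2,4-dimethoxybenzyl)oxy]-6-methoxy-4-[2-(4-methoxyphenyl)ethyl]phenyl}-4,4,4-trifluoro-3-oxobutanoate (racemic) | COC(=O)C(C(=O)C(F)(F)F)c1c(OCc2ccc(OC)cc2OC)cc(CCc2ccc(OC)cc2)cc1OC
F0 | step 15 | none | none
A1 | alternative 1 | trans-2-(2,4-dimethoxyphenyl)-3-(3,5-dimethoxyphenyl)-6-[2-(4-methoxyphenyl)ethyl]-3,5,6,7-tetrahydro-1-benzofuran-4(2H)-one (either C6 epimer) | COc1ccc(CCC2CC(=O)C3=C(C2)O[C@H](c2ccc(OC)cc2OC)[C@H]3c2cc(OC)cc(OC)c2)cc1
A2 | alternative 1 | trans-1-(2,4-dimethoxyphenyl)-2-(3,5-dimethoxyphenyl)-6-[2-(4-methoxyphenyl)ethyl]spiro[2.5]octane-4,8-dione | COc1ccc(CCC2CC(=O)C3(C(=O)C2)[C@H](c2ccc(OC)cc2OC)[C@H]3c2cc(OC)cc(OC)c2)cc1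
A3 | alternative 2 | 1,2,2-triarylethyl boronic ester of 1,2-dimethylacenaphthylene-1,2-diol bearing the 2,4-dimethoxyphenyl group on the boron-bound carbon and the 3,5-dimethoxyphenyl and ring A aryl groups on the next carbon | C[C@@]12OB([C@@H](c4ccc(OC)cc4OC)[C@@H](c4cc(OC)cc(OC)c4)c4c(OC)cc(CCc5ccc(OC)cc5)cc4OCOC)O[C@]1(C)c1cccc3cccc2c13
A4 | alternative 2 | (E)-2-{2-methoxy-6-(methoxymethoxy)-4-[2-(4-methoxyphenyl)ethyl]phenyl}ethenyl boronic ester of 1,2-dimethylacenaphthylene-1,2-diol | C[C@@]12OB(/C=C/c4c(OC)cc(CCc5ccc(OC)cc5)cc4OCOC)O[C@]1(C)c1cccc3cccc2c13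
A5 | alternative 2 | (2,4-dimethoxyphenyl)lithium | [Li]c1ccc(OC)cc1OC
A6 | alternative 2 | 3,5-dimethoxyphenyl trifluoromethanesulfonate | COc1cc(OC)cc(OS(=O)(=O)C(F)(F)F)c1
A7 | alternative 3 | methyl (2S,3S)-2-(2,4-dimethoxyphenyl)-4-methoxy-6-[2-(4-methoxyphenyl)ethyl]-2,3-dihydro-1-benzofuran-3-carboxylate (trans; identical with 15) | COc1ccc(CCc2cc(OC)c3c(c2)O[C@H](c2ccc(OC)cc2OC)[C@H]3C(=O)OC)cc1
A8 | alternative 3 | 3-diazo-2-(2,4-dimethoxyphenyl)-5-methoxy-7-[2-(4-methoxyphenyl)ethyl]-2,3-dihydro-4H-chromen-4-one (C2 arranged as in the target; descriptor 2R) | COc1ccc(CCc2cc(OC)c3c(c2)O[C@H](c2ccc(OC)cc2OC)C(=[N+]=[N-])C3=O)cc1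
A9 | alternative 3 | (2S)-2-(2,4-dimethoxyphenyl)-5-methoxy-7-[2-(4-methoxyphenyl)ethyl]-2,3-dihydro-4H-chromen-4-one | COc1ccc(CCc2cc(OC)c3c(c2)O[C@H](c2ccc(OC)cc2OC)CC3=O)cc1
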